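**Retrosynthetic overview**
1. Ring A is bought as 2-amino-3-bromophenol (1). Through its diazonium salt (2) it becomes ortho-quinone diazide 3, a cyclic α-diazo ketone whose phenol ortho carbon acts as an acceptor (α-oxo carbenoid, an enolonium-type synthon).
2. Ring B is bought as 2-bromophenol (4), the oxygen donor.
3. Key disconnection: the ether O–C2 bond of ring A, made by O–H insertion of the carbenoid from 3 into 4. This joins a phenol ortho carbon and a phenol oxygen, both normally nucleophilic, and gives phenol 5 with its OH already free.
4. Last bonds made (first disconnected): C4–Br and C6–Br of ring A, by OH-directed dibromination of 5 through monobromide 6 to target 7.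
5. No ring is formed: both benzene rings are bought intact, and the ether C–O bond is the only bond between them.

Assumption: the target, 3,4,6-tribromo-2-(2-bromophenoxy)phenol, has no stereocentre and no hindered axis, so it is made as the single achiral compound the SMILES describes.

**Route**

Step 1
Reactants: 1 2-amino-3-bromophenol
Product: 3 5-bromo-6-diazocyclohexa-2,4-dien-1-one, via 2-bromo-6-hydroxybenzenediazonium chloride 2 (not isolated)
Conditions: NaNO2 (1.05 equiv), 2 M aq. HCl, 0 °C, 30 min; then NaHCO3 to pH 7, CH2Cl2 extraction, dark, below 20 °C; dried and solvent-switched to PhCF3 without taking to dryness (energetic)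
Reagents that add atoms: sodium nitrite, [Na+].[O-]N=O
Why: Diazotization of the primary arylamine, then deprotonation of the acidic ortho-hydroxy diazonium ion (pKa about 4), gives the neutral, extractable diazo oxide (ortho-quinone diazide); no stereocentre is created.

Step 2
Reactants: 3 5-bromo-6-diazocyclohexa-2,4-dien-1-one + 4 2-bromophenol
Product: 5 3-bromo-2-(2-bromophenoxy)phenol
Conditions: Rh2(OAc)4 (2 mol%), 4 (3 equiv), PhCF3, 60 °C, 3 added by syringe pump over 3 h, dark, argon
Reagents that add atoms: none
Why: Proposed new method: dirhodium tetraacetate removes N2 from the cyclic α-diazo ketone 3 to give an electrophilic quinoid α-oxo carbenoid at the carbon between C=O and C–Br, the oxygen of 4 adds to it, and proton transfer with re-aromatization of ring A gives the free ortho-aryloxy phenol with the C–Br bonds untouched; the closest known reactions are dirhodium-catalysed O–H insertion of α-diazo ketones into phenols and carbene transfer from quinone diazides (O–H insertion into alcohols, cyclopropanation); no stereocentre is created.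

Step 3
Reactants: 5 3-bromo-2-(2-bromophenoxy)phenol
Product: 7 3,4,6-tribromo-2-(2-bromophenoxy)phenol, via 3,4-dibromo-2-(2-bromophenoxy)phenol 6 (not isolated)
Conditions: Br2 (2.05 equiv), AcOH–CH2Cl2 (1:1), 0 °C to 20 °C, 2 h
Reagents that add atoms: bromine, BrBr
Why: Electrophilic aromatic bromination in which the free OH, the strongest donor, directs bromine mainly to its para position (C4) first and then to its ortho position (C6); C5 is meta to OH and ring B is a bromine-deactivated diaryl ether ring that reacts only after ring A is filled; no stereocentre is created.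

**Compound list**
1 | 2-amino-3-bromophenol | Nc1c(O)cccc1Br | starting material
2 | 2-bromo-6-hydroxybenzenediazonium chloride | Oc1cccc(Br)c1[N+]#N.[Cl-] | intermediate
3 | 5-bromo-6-diazocyclohexa-2,4-dien-1-one (ortho-quinone diazide of ring A) | O=C1C=CC=C(Br)C1=[N+]=[N-] | intermediate
4 | 2-bromophenol | Oc1ccccc1Br | starting material
5 | 3-bromo-2-(2-bromophenoxy)phenol | Oc1cccc(Br)c1Oc1ccccc1Br | intermediate
6 | 3,4-dibromo-2-(2-bromophenoxy)phenol | Oc1ccc(Br)c(Br)c1Oc1ccccc1Br | intermediate
7 | 3,4,6-tribromo-2-(2-bromophenoxy)phenol | Oc1c(Br)cc(Br)c(Br)c1Oc1ccccc1Br | target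

**Totals**
Total step count: 3. Longest linear sequence: 3 (1 → 3 → 5 → 7).

**Steps most likely to fail, with fallbacks**

Step 2 is the greatest risk. The carbenoid may attack a ring C–H of 4 instead of the O–H, or 3 may ring-contract by Wolff rearrangement. The fallback sets out from 4 and comes back at 5. Compound 4 is joined by nucleophilic aromatic substitution (K2CO3, DMF, 90 °C) to commercial 3-bromo-2-fluorobenzaldehyde (O=Cc1cccc(Br)c1F), whose fluoride is activated by the ortho formyl group, to give 3-bromo-2-(2-bromophenoxy)benzaldehyde F1. Baeyer–Villiger oxidation with aryl migration (mCPBA, CH2Cl2) gives 3-bromo-2-(2-bromophenoxy)phenyl formate F2. Methanolysis (cat. K2CO3, MeOH) then gives 5.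

Step 1 is the next risk. Compound 3 is light- and heat-sensitive and energetic, and may not survive extraction and drying. The fallback sets out from 1 and comes back at 5. Compound 1 is diazotized as before to 2, which is not neutralized but quenched with KI to give stable 3-bromo-2-iodophenol F3. Methylation (MeI, K2CO3, acetone) gives 1-bromo-2-iodo-3-methoxybenzene F4. An iodide-selective Ullmann ether coupling with 4 (CuI, N,N-dimethylglycine, Cs2CO3, dioxane, 90 °C) gives 1-bromo-2-(2-bromophenoxy)-3-methoxybenzene F5. BBr3 (CH2Cl2, −78 to 0 °C) cleaves the methyl ether to 5.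

Step 3 is the least risky. A third bromine may enter ring B para to the ether oxygen, or the second bromination may stall. The fallback sets out from 4 and comes back at 7, with all three ring A bromines in place before the ether bond is made. Commercial 2,4,5-tribromophenol (Oc1cc(Br)c(Br)cc1Br) is nitrated at its only free ortho position (HNO3, AcOH, 15 °C) to 3,4,6-tribromo-2-nitrophenol F6. Reduction (Fe, NH4Cl, EtOH–H2O, 70 °C) gives 2-amino-3,4,6-tribromophenol F7. Diazotization (NaNO2, aq. HCl–AcOH, 0 °C) gives 2,3,5-tribromo-6-hydroxybenzenediazonium chloride F8, and neutralization (NaHCO3) gives 2,4,5-tribromo-6-diazocyclohexa-2,4-dien-1-one F9. The same Rh2(OAc)4-catalysed O–H insertion with 4 (PhCF3, 60 °C) then gives 7 directly, with no bromination after the union.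

**Further compounds**
F1 | step 2 | 3-bromo-2-(2-bromophenoxy)benzaldehyde | O=Cc1cccc(Br)c1Oc1ccccc1Br
F2 | step 2 | 3-bromo-2-(2-bromophenoxy)phenyl formate | O=COc1cccc(Br)c1Oc1ccccc1Br
F3 | step 1 | 3-bromo-2-iodophenol | Oc1cccc(Br)c1I
F4 | step 1 | 1-bromo-2-iodo-3-methoxybenzene | COc1cccc(Br)c1I
F5 | step 1 | 1-bromo-2-(2-bromophenoxy)-3-methoxybenzene | COc1cccc(Br)c1Oc1ccccc1Br
F6 | step 3 | 3,4,6-tribromo-2-nitrophenol | Oc1c(Br)cc(Br)c(Br)c1[N+](=O)[O-]
F7 | step 3 | 2-amino-3,4,6-tribromophenol | Nc1c(O)c(Br)cc(Br)c1Br
F8 | step 3 | 2,3,5-tribromo-6-hydroxybenzenediazonium chloride | Oc1c(Br)cc(Br)c(Br)c1[N+]#N.[Cl-]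
F9 | step 3 | 2,4,5-tribromo-6-diazocyclohexa-2,4-dien-1-one | O=C1C(Br)=CC(Br)=C(Br)C1=[N+]=[N-]
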